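## Structural features

β-Collatolic acid is an achiral diaryl ether, so no stereocentre has to be set or protected and no stereocentres stand next to each other. Ring A is a benzoic acid with five substituents: CO2H at C1', OH at C2' and C4', the bridging oxygen at C5' and a 2-oxoheptyl chain at C6'. Ring B is the benzenoid ring of a 6-methoxy-3-pentylisocoumarin and carries the bridging oxygen at C8, peri to the lactone carbonyl C1. The ether oxygen is flanked on ring A by an oxygenated carbon and by the carbon bearing the ketone chain, and on ring B by the carbon bearing the lactone carbonyl. This crowded Ar–O–Ar bond is the real difficulty. The fragile groups are four: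
- the 2-(2-oxoheptyl)benzoic acid of ring A, which can cyclodehydrate to a second isocoumarin or condense under base;
- the salicylic acid, which can decarboxylate;
- the enol lactone of ring B, which hydroxide opens and hydrogen can reduce;
- the single methyl ether, which must survive while the other phenol and acid groups are unmasked.

Both rings contain the same C7 ketone unit, open on ring A and lactonised on ring B, so the two must be treated differently. The feature used by the key step is that on ring B the ether oxygen on C8 and the carbonyl carbon C1 on C8a sit on adjacent carbons. An aryne C8≡C8a can take up this nucleophile/electrophile pair in one operation, and an oxygen substituent at C4a (later replaced by the alkyne carbon C4) directs the regiochemistry.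

## Logic of the disconnections

**29 ⇒ 28.** The three O–CH2Ph bonds are cut (ethers at C2' and C4', ester at C1'). The salicylic/resorcylic acid of ring A is the most sensitive part and is revealed last. The forward step must spare the C6 methyl ether and the C3=C4 enol lactone and must not dehydrate the keto acid, so a non-reductive Lewis acid cleavage at low temperature with a cation scavenger is required.

**28 ⇒ 27.** The lactone bond O2–C3 is cut. The pyranone ring is traced back to an ester carbonyl and an alkyne on neighbouring carbons, which turns ring B into a plain 2-alkynylbenzoate. The forward step must close 6-endo rather than 5-exo and must allow the ester alkyl group to leave.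

**27 ⇒ 25 + 26.** The sp2–sp bond C4a–C4 is cut. The whole C7 chain of ring B then comes from the commodity alkyne 26. The price is a leaving group at C4a, which means an oxygen at that carbon; this same oxygen is the regiochemical control element of the aryne.

**25 ⇒ 24 ⇒ 23.** The S–O bond of the sulfonate is cut, then the two acetals are put back. One aqueous acid treatment frees the C4a phenol and the ring A ketone together. The demand is that the free ketone meets only weak bases in the following steps.

**23 ⇒ 22.** The ester O–CH3 bond is cut. The methyl ester masks the acid during sulfonylation and coupling and supplies the carbonyl oxygen for lactone closure. Because the acid has two ortho substituents, the forward step must be alkylation of the carboxylate, not acyl substitution.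

**22 ⇒ 18 + 8 + 19.** The bonds C8–O and C8a–C1 are cut together. These are the most hindered bond of the molecule and its ortho neighbour, and both can be formed across aryne 21 released from 8. Ring B is thereby reduced to a trisubstituted benzene and rings A and B are joined late and convergently. The forward step needs four things:
- regiocontrol from the alkoxy group next to the triple bond;
- a medium without proton donors;
- a preformed phenoxide 20;
- no enolisable ketone, which is why 18 carries a dioxolane.

**8 ⇒ 5.** The C–Si and S–O bonds are cut. Silicon is delivered from oxygen to carbon by a retro-Brook shift, which requires a halogen ortho to the phenol.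

**5 ⇒ 4.** The C–Br bond is cut. The forward step must brominate ortho to the free hydroxyl (C6) and not at C5, which the two ether oxygens activate.

**4 ⇒ 2 ⇒ 1.** The aryl C–O bond (made from aryl–CHO by oxidation) and the acetal O–CH2 bond are cut. The 1,2,4-trioxygenated ring with three different oxygens comes from the cheap salicylaldehyde 1; its formyl carbon is exchanged for the oxygen that later becomes the sulfonate.

**18 ⇒ 16.** The C5'–O bond is cut back to C5'–Br. The forward step must turn an aryl bromide into a phenol in the presence of two esters and a ketal.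

**16 ⇒ 15 ⇒ 11 + 13.** The ketal is removed and the benzylic CH2–C(=O) bond is cut. The ketone chain is attached by lateral metalation of the toluate methyl group. The acyl donor must not over-add and must not be enolised, so 13 is made from 12.

**11 ⇒ 10 ⇒ 9.** The C5'–Br bond and three O–benzyl bonds are cut, leading to the purchasable acid 9. Bromination must go to C5' (next to the methyl group), not to C3' (between the two ether oxygens).

## Other disconnections considered

**Alternative 1:** The cut is C1'–C6' of ring A, which unravels that ring to the acyclic triketo ester A2 (allyl 6-aryloxy-3,5,7-trioxo-8-(dioxolanyl)octanoate). A2 already carries the isocoumarin, introduced as the phenol A3. In the forward key step a mild base (Et3N or Cs2CO3) lets the C2 methylene add to the C7 ketone, and dehydration with enolisation gives the aromatic ring of A1.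

- In favour: the closure is a biomimetic aldol aromatisation of a known reaction type. Ring A is formed with all substituents already in place. The crowded ether is made earlier at an sp3 carbon, which is easier than an Ar–O–Ar coupling. The allyl ester and the dioxolane of A1 come off with zerovalent palladium and dilute acid, so no boron Lewis acid is needed.
- Equal or better: on precedent for the key step and on mildness of the final deprotection this alternative is the better of the two.
- Against: A2 has three ketones, an ester and an α-aryloxy group. It can close in several other ways: aldol of C8 onto C3, pyranone formation through an enol oxygen and the ester, and Claisen closure. Its most acidic C–H (C6, between two ketones) gives an unproductive enolate. Assembly of such a chain needs masked polyketide building blocks.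
- Comparison: structurally it avoids the hindered O-arylation. Mechanistically it exchanges one selectivity problem (aryl anion capture) for a harder one (mode of cyclisation). In step economy it should be longer, because A3 and A2 together need more operations than 8 and 18.

**Alternative 2:** The cuts are C6–C7, C8–C8a and C5–C6 of ring B, leading to the aryl ethynyl ether A5 of ring A and the vinyl diazo keto ester A6. In the forward key step irradiation of A6 triggers a Wolff rearrangement to a vinylketene. This adds to A5 by [2+2] cycloaddition with the ketene carbon bonding to the unsubstituted alkyne carbon. Ring opening of the cyclobutenone, 6π-electrocyclisation and tautomerisation then give phenol A4.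

- In favour: three C–C bonds and a benzene ring are formed in one metal-free operation. The polarity of the ynol ether fixes the position of the aryloxy group. The new hydroxyl appears at C6, where the methyl ether is needed.
- Equal or better: in bonds formed per step it is better than the chosen key step (three bonds and a ring against two bonds). In regiocontrol it is equal. It has no aryl anion that could be protonated.
- Against: A5 must be made from a hindered phenol through a dihalovinyl ether and strong base, which is hard to reconcile with the ester. A6 is a vinyl diazo ketone and is prone to close to a pyrazole. After the key step A4 still needs O-methylation, removal of two methoxymethyl groups, a tert-butyl ester and two dioxolanes, and lactonisation of ring B only. Both rings then hold the same keto-ester motif, so their differentiation rests on the ester type alone; in the chosen plan only ring B has an alkyne.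
- Comparison: step count is similar or higher, and the precursors are less stable.

**Alternative 3:** The cuts are C4a–C4 and O2–C3, leading to the benzoic acid A8 (ring B without any substituent at C4a) and the sulfoxonium ylide A9. In the forward key step [Cp*RhCl2]2 (trivalent rhodium; Cp* is pentamethylcyclopentadienyl) with AgSbF6 metalates the only free ortho C–H of the carboxylate. Carbene transfer from A9 with loss of dimethyl sulfoxide forms C4a–C4, and cyclodehydration closes the pyranone to give A7.

- In favour: C4a needs no oxygen, so acetal removal, sulfonylation, alkynylation and gold cyclisation shrink to one step. The reaction type is established for benzoic acids. There is only one ortho C–H, so site selectivity is not in question.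
- Equal or better: in step economy (about three steps shorter) and in precedent this alternative is the better of the two. In regiocontrol it is equal.
- Against: A8 would come from a copper-mediated coupling of 18 with A10, a forcing Ullmann-type reaction on a phenol with two ortho substituents. The aryne reaches the same ether under mild fluoride conditions. The cationic rhodium/silver system at elevated temperature, usually with an acid additive, endangers the dioxolane. If the ketone of ring A were released, the same cyclodehydration could also close ring A. The benzyl ester and ether oxygens offer competing coordination sites.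
- Comparison: the chosen plan is kept because it forms the hardest bond and the neighbouring carboxyl in one metal-free, substituent-controlled operation. The cost is a longer endgame.

Key step: step 11

Remark on the chemistry: orsellinic acid 9, itself a catalogue compound, is used instead of its methyl ester. The ring A carboxyl must end as a benzyl ester, and exchanging a doubly ortho-substituted methyl ester would cost two extra steps. The target has no stereocentre.

## Route

Step 1
Reactants: 1 2-hydroxy-4-methoxybenzaldehyde
Product: 2 4-methoxy-2-(methoxymethoxy)benzaldehyde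
Conditions: MOMCl, i-Pr2NEt, CH2Cl2, 0 °C → rt
Reagents that add atoms: chloromethyl methyl ether, COCCl
Why: O-alkylation of the phenol with an α-chloro ether (methoxymethyl protection); the amine base leaves the aldehyde untouched.

Step 2
Reactants: 2 4-methoxy-2-(methoxymethoxy)benzaldehyde
Product: 4 4-methoxy-2-(methoxymethoxy)phenol, via aryl formate 3 (not isolated)
Conditions: mCPBA, NaHCO3, CH2Cl2, 0 °C → rt; then K2CO3, MeOH, rt
Reagents that add atoms: 3-chloroperoxybenzoic acid, O=C(OO)c1cccc(Cl)c1
Why: Dakin oxidation run as a Baeyer–Villiger reaction: the electron-rich aryl group migrates in the peracid adduct to give formate 3, which mild methanolysis cleaves; the buffered medium spares the acetal.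

Step 3
Reactants: 4 4-methoxy-2-(methoxymethoxy)phenol
Product: 5 2-bromo-4-methoxy-6-(methoxymethoxy)phenol
Conditions: NBS (1.0 equiv), i-Pr2NH (10 mol %), CH2Cl2, −40 → 0 °C
Reagents that add atoms: N-bromosuccinimide, O=C1CCC(=O)N1Br
Why: Amine-catalysed ortho-bromination of a phenol: the N-bromoamine formed in situ is delivered within a hydrogen-bonded ammonium phenoxide pair to the only free ortho carbon C6. This should override undirected attack at C5, which the two ether oxygens would otherwise favour; the para position is blocked.

Step 4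
Reactants: 5 2-bromo-4-methoxy-6-(methoxymethoxy)phenol
Product: 8 4-methoxy-2-(methoxymethoxy)-6-(trimethylsilyl)phenyl trifluoromethanesulfonate, via aryl silyl ether 6 (not isolated), via lithium silylphenoxide 7 (not isolated)
Conditions: HMDS, THF, 65 °C, then evaporation; n-BuLi, THF, −78 °C; Tf2O, −78 → 0 °C
Reagents that add atoms: hexamethyldisilazane, C[Si](C)(C)N[Si](C)(C)C; trifluoromethanesulfonic anhydride, O=S(=O)(OS(=O)(=O)C(F)(F)F)C(F)(F)F
Why: O-silylation, bromine–lithium exchange and 1,3 O→C silyl shift (retro-Brook rearrangement) give phenoxide 7, which is sulfonylated in the same flask; halogen–metal exchange at −78 °C is faster than any acetal-directed ortho-lithiation.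

Step 5
Reactants: 9 orsellinic acid (2,4-dihydroxy-6-methylbenzoic acid)
Product: 10 benzyl 2,4-bis(benzyloxy)-6-methylbenzoate
Conditions: BnBr (3.5 equiv), K2CO3, DMF, 60 °C
Reagents that add atoms: benzyl bromide, BrCc1ccccc1
Why: Exhaustive SN2 benzylation (carboxylate first, then both phenols); once the acid is esterified, the decarboxylation typical of this acid is no longer possible.

Step 6
Reactants: 10 benzyl 2,4-bis(benzyloxy)-6-methylbenzoate
Product: 11 benzyl 2,4-bis(benzyloxy)-5-bromo-6-methylbenzoate
Conditions: NBS (1.05 equiv), MeCN, 0 °C → rt, dark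
Reagents that add atoms: N-bromosuccinimide, O=C1CCC(=O)N1Br
Why: Electrophilic aromatic bromination; C5 is para to one benzyloxy group and ortho to the other and is less hindered than C3, which lies between two benzyloxy groups. Polar solvent in the dark suppresses radical benzylic bromination.

Step 7
Reactants: 12 hexanoyl chloride
Product: 13 N-methoxy-N-methylhexanamide
Conditions: MeNHOMe·HCl, pyridine, CH2Cl2, 0 °C → rt
Reagents that add atoms: N,O-dimethylhydroxylamine hydrochloride, CNOC.Cl
Why: N-acylation of the hydroxylamine by the acid chloride (amide formation) gives the acyl donor for a Weinreb ketone synthesis.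

Step 8
Reactants: 11 benzyl 2,4-bis(benzyloxy)-5-bromo-6-methylbenzoate; 13 N-methoxy-N-methylhexanamide
Product: 15 benzyl 2,4-bis(benzyloxy)-5-bromo-6-(2-oxoheptyl)benzoate, via benzylic lithium compound 14 (not isolated)
Conditions: LiN(i-Pr)2 (LDA, 1.1 equiv), THF, −78 °C; 13, −78 → −40 °C; aq. NH4Cl
Reagents that add atoms: none
Why: Lateral lithiation of the ortho-toluate gives the ester-stabilised anion 14. The Weinreb ketone synthesis stops at the chelated tetrahedral adduct, so neither over-addition nor enolisation of the product ketone occurs before work-up; the amide base does not exchange the aryl bromide.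

Step 9
Reactants: 15 benzyl 2,4-bis(benzyloxy)-5-bromo-6-(2-oxoheptyl)benzoate
Product: 16 benzyl 2,4-bis(benzyloxy)-5-bromo-6-[(2-pentyl-1,3-dioxolan-2-yl)methyl]benzoate
Conditions: TMSOCH2CH2OTMS, TMSOTf (5 mol %), CH2Cl2, −78 → −20 °C
Reagents that add atoms: 1,2-bis(trimethylsilyloxy)ethane, C[Si](C)(C)OCCO[Si](C)(C)C
Why: Silyl-triflate-catalysed ketalisation with the bis-silyl ether of ethylene glycol runs cold and without water, so the keto ester is not exposed to conditions that would close it to an isocoumarin.

Step 10
Reactants: 16 benzyl 2,4-bis(benzyloxy)-5-bromo-6-[(2-pentyl-1,3-dioxolan-2-yl)methyl]benzoate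
Product: 18 benzyl 2,4-bis(benzyloxy)-5-hydroxy-6-[(2-pentyl-1,3-dioxolan-2-yl)methyl]benzoate, via aryl diisopropyl boronate 17 (not isolated)
Conditions: B(Oi-Pr)3, n-BuLi, toluene/THF, −78 °C (in-situ quench); then 30% H2O2, 1 M NaOH, 0 °C
Reagents that add atoms: hydrogen peroxide, OO
Why: Bromine–lithium exchange with in-situ borylation, then boronate oxidation (1,2-aryl shift from boron to oxygen), converts C–Br into C–OH. The borate traps the aryllithium before it can attack the doubly ortho-substituted benzyl ester.

Step 11
Reactants: 18 benzyl 2,4-bis(benzyloxy)-5-hydroxy-6-[(2-pentyl-1,3-dioxolan-2-yl)methyl]benzoate; 8 4-methoxy-2-(methoxymethoxy)-6-(trimethylsilyl)phenyl trifluoromethanesulfonate; 19 carbon dioxide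
Product: 22 2-{4,6-bis(benzyloxy)-3-[(benzyloxy)carbonyl]-2-[(2-pentyl-1,3-dioxolan-2-yl)methyl]phenoxy}-4-methoxy-6-(methoxymethoxy)benzoic acid, via potassium phenoxide 20 (not isolated), via aryne 21 (not isolated)
Conditions: KH (1.05 equiv), 18-crown-6, THF, 0 °C; CO2 (1 atm); 8 (1.4 equiv) added over 4 h, KF (3 equiv), 0 °C → rt; aq. NaH2PO4
Reagents that add atoms: none
Why: Proposed new method: fluoride attacks silicon of 8 and loss of triflate gives aryne 21; the inductively withdrawing methoxymethoxy group beside the triple bond distorts the aryne so that the remote carbon (future C8) is the electrophilic terminus and negative charge develops at the carbon next to that oxygen (future C8a). The crown-ether-separated phenoxide 20 adds through oxygen at C8 (C8–O), and the aryl anion at C8a, which has no ortho leaving group and no proton donor within reach, adds to dissolved 19 (C8a–C1). The closest known reaction types are the three-component union of arynes, amines and CO2 to anthranilic acids and the fluoride-induced O-arylation of phenols by silylaryl triflates; the combination with a phenoxide nucleophile has not been shown. No ring is closed and no stereocentre is created. Regioselectivity is secured by the alkoxy substituent of the aryne, and O- over C-arylation by the fact that both ortho positions and the para position of 20 are substituted. Carboxylation over protonation is secured by forming 20 with KH beforehand, so that no O–H acid is present, and by working in THF and not in acetonitrile. Slow addition of 8 keeps the aryne concentration low, which limits arylation of the product carboxylate, and room temperature keeps the reversible O-carboxylation of 20 on the side of the free phenoxide.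

Step 12
Reactants: 22 2-{4,6-bis(benzyloxy)-3-[(benzyloxy)carbonyl]-2-[(2-pentyl-1,3-dioxolan-2-yl)methyl]phenoxy}-4-methoxy-6-(methoxymethoxy)benzoic acid
Product: 23 benzyl 2,4-bis(benzyloxy)-5-[5-methoxy-2-(methoxycarbonyl)-3-(methoxymethoxy)phenoxy]-6-[(2-pentyl-1,3-dioxolan-2-yl)methyl]benzoate
Conditions: MeI, K2CO3, DMF, rt
Reagents that add atoms: iodomethane, CI
Why: SN2 O-alkylation of the carboxylate; alkylation at oxygen is not slowed by the two ortho substituents that would block an acid-catalysed esterification.

Step 13
Reactants: 23 benzyl 2,4-bis(benzyloxy)-5-[5-methoxy-2-(methoxycarbonyl)-3-(methoxymethoxy)phenoxy]-6-[(2-pentyl-1,3-dioxolan-2-yl)methyl]benzoate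
Product: 24 benzyl 2,4-bis(benzyloxy)-5-[3-hydroxy-5-methoxy-2-(methoxycarbonyl)phenoxy]-6-(2-oxoheptyl)benzoate
Conditions: 2 M aq. HCl, THF, 45 °C
Reagents that add atoms: water, O
Why: Acid-catalysed hydrolysis of both acetals (aryl methoxymethyl ether and dioxolane) in one operation, the ketone oxygen coming from water; the esters, benzyl ethers and diaryl ether are inert to dilute aqueous acid at this temperature.

Step 14
Reactants: 24 benzyl 2,4-bis(benzyloxy)-5-[3-hydroxy-5-methoxy-2-(methoxycarbonyl)phenoxy]-6-(2-oxoheptyl)benzoate
Product: 25 benzyl 2,4-bis(benzyloxy)-5-{5-methoxy-2-(methoxycarbonyl)-3-[(trifluoromethanesulfonyl)oxy]phenoxy}-6-(2-oxoheptyl)benzoate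
Conditions: Tf2O, pyridine, CH2Cl2, 0 °C
Reagents that add atoms: trifluoromethanesulfonic anhydride, O=S(=O)(OS(=O)(=O)C(F)(F)F)C(F)(F)F
Why: O-sulfonylation of the phenol; pyridine is too weak a base to enolise the ketone toward an enol triflate.

Step 15
Reactants: 25 benzyl 2,4-bis(benzyloxy)-5-{5-methoxy-2-(methoxycarbonyl)-3-[(trifluoromethanesulfonyl)oxy]phenoxy}-6-(2-oxoheptyl)benzoate; 26 hept-1-yne
Product: 27 benzyl 2,4-bis(benzyloxy)-5-[3-(hept-1-yn-1-yl)-5-methoxy-2-(methoxycarbonyl)phenoxy]-6-(2-oxoheptyl)benzoate
Conditions: PdCl2(PPh3)2 (5 mol %), CuI (10 mol %), Et3N, DMF, 70 °C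
Reagents that add atoms: none
Why: Sonogashira coupling: zerovalent palladium, formed in situ from the divalent palladium precatalyst, inserts into the C–OTf bond activated by the ortho ester; transmetalation from the copper acetylide and reductive elimination form C4a–C4.

Step 16
Reactants: 27 benzyl 2,4-bis(benzyloxy)-5-[3-(hept-1-yn-1-yl)-5-methoxy-2-(methoxycarbonyl)phenoxy]-6-(2-oxoheptyl)benzoate
Product: 28 benzyl 2,4-bis(benzyloxy)-5-[(6-methoxy-1-oxo-3-pentyl-1H-isochromen-8-yl)oxy]-6-(2-oxoheptyl)benzoate
Conditions: AuCl3 (10 mol %), MeCN, H2O (2 equiv), 50 °C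
Reagents that add atoms: water, O
Why: Gold-catalysed 6-endo-dig lactonisation: the ester carbonyl oxygen attacks the alkyne activated by trivalent gold at the carbon bearing the pentyl group. The resulting 1-methoxyisochromenylium ion is hydrolysed by water with loss of methanol, and protodeauration gives the isocoumarin.

Step 17
Reactants: 28 benzyl 2,4-bis(benzyloxy)-5-[(6-methoxy-1-oxo-3-pentyl-1H-isochromen-8-yl)oxy]-6-(2-oxoheptyl)benzoate
Product: 29 β-collatolic acid, 2,4-dihydroxy-5-[(6-methoxy-1-oxo-3-pentyl-1H-isochromen-8-yl)oxy]-6-(2-oxoheptyl)benzoic acid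
Conditions: BCl3 (6 equiv), C6HMe5 (6 equiv), CH2Cl2, −78 → −20 °C; MeOH quench
Reagents that add atoms: none
Why: Lewis-acid debenzylation: BCl3 ionises the benzyl–oxygen bonds of both ethers and the ester, and pentamethylbenzene traps the benzyl cations by Friedel–Crafts alkylation. The methyl ether, which is not chelated to a carbonyl, and the lactone should remain.

## Compound list

1 | 2-hydroxy-4-methoxybenzaldehyde | COc1ccc(C=O)c(O)c1 | starting material
2 | 4-methoxy-2-(methoxymethoxy)benzaldehyde | COCOc1cc(OC)ccc1C=O | intermediate
3 | 4-methoxy-2-(methoxymethoxy)phenyl formate | COCOc1cc(OC)ccc1OC=O | intermediate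
4 | 4-methoxy-2-(methoxymethoxy)phenol | COCOc1cc(OC)ccc1O | intermediate
5 | 2-bromo-4-methoxy-6-(methoxymethoxy)phenol | COCOc1cc(OC)cc(Br)c1O | intermediate
6 | [2-bromo-4-methoxy-6-(methoxymethoxy)phenoxy]trimethylsilane | COCOc1cc(OC)cc(Br)c1O[Si](C)(C)C | intermediate
7 | lithium 4-methoxy-2-(methoxymethoxy)-6-(trimethylsilyl)phenoxide | COCOc1cc(OC)cc([Si](C)(C)C)c1[O-].[Li+] | intermediate
8 | 4-methoxy-2-(methoxymethoxy)-6-(trimethylsilyl)phenyl trifluoromethanesulfonate | COCOc1cc(OC)cc([Si](C)(C)C)c1OS(=O)(=O)C(F)(F)F | intermediate
9 | orsellinic acid (2,4-dihydroxy-6-methylbenzoic acid) | Cc1cc(O)cc(O)c1C(=O)O | starting material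
10 | benzyl 2,4-bis(benzyloxy)-6-methylbenzoate | Cc1cc(OCc2ccccc2)cc(OCc2ccccc2)c1C(=O)OCc1ccccc1 | intermediate
11 | benzyl 2,4-bis(benzyloxy)-5-bromo-6-methylbenzoate | Cc1c(Br)c(OCc2ccccc2)cc(OCc2ccccc2)c1C(=O)OCc1ccccc1 | intermediate
12 | hexanoyl chloride | CCCCCC(=O)Cl | starting material
13 | N-methoxy-N-methylhexanamide | CCCCCC(=O)N(C)OC | intermediate
14 | benzylic lithium compound of 11 | [Li]Cc1c(Br)c(OCc2ccccc2)cc(OCc2ccccc2)c1C(=O)OCc1ccccc1 | intermediate
15 | benzyl 2,4-bis(benzyloxy)-5-bromo-6-(2-oxoheptyl)benzoate | CCCCCC(=O)Cc1c(Br)c(OCc2ccccc2)cc(OCc2ccccc2)c1C(=O)OCc1ccccc1 | intermediate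
16 | benzyl 2,4-bis(benzyloxy)-5-bromo-6-[(2-pentyl-1,3-dioxolan-2-yl)methyl]benzoate | CCCCCC1(Cc2c(Br)c(OCc3ccccc3)cc(OCc3ccccc3)c2C(=O)OCc2ccccc2)OCCO1 | intermediate
17 | benzyl 2,4-bis(benzyloxy)-5-[bis(propan-2-yloxy)boranyl]-6-[(2-pentyl-1,3-dioxolan-2-yl)methyl]benzoate | CCCCCC1(Cc2c(B(OC(C)C)OC(C)C)c(OCc3ccccc3)cc(OCc3ccccc3)c2C(=O)OCc2ccccc2)OCCO1 | intermediate
18 | benzyl 2,4-bis(benzyloxy)-5-hydroxy-6-[(2-pentyl-1,3-dioxolan-2-yl)methyl]benzoate (ring A phenol) | CCCCCC1(Cc2c(O)c(OCc3ccccc3)cc(OCc3ccccc3)c2C(=O)OCc2ccccc2)OCCO1 | intermediate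
19 | carbon dioxide | O=C=O | starting material
20 | potassium phenoxide of 18 | CCCCCC1(Cc2c([O-])c(OCc3ccccc3)cc(OCc3ccccc3)c2C(=O)OCc2ccccc2)OCCO1.[K+] | intermediate
21 | 3-(methoxymethoxy)-5-methoxybenzyne | COCOC1=CC(OC)=CC#C1 | intermediate
22 | 2-{4,6-bis(benzyloxy)-3-[(benzyloxy)carbonyl]-2-[(2-pentyl-1,3-dioxolan-2-yl)methyl]phenoxy}-4-methoxy-6-(methoxymethoxy)benzoic acid | CCCCCC1(Cc2c(Oc3cc(OC)cc(OCOC)c3C(=O)O)c(OCc3ccccc3)cc(OCc3ccccc3)c2C(=O)OCc2ccccc2)OCCO1 | intermediate
23 | benzyl 2,4-bis(benzyloxy)-5-[5-methoxy-2-(methoxycarbonyl)-3-(methoxymethoxy)phenoxy]-6-[(2-pentyl-1,3-dioxolan-2-yl)methyl]benzoate | CCCCCC1(Cc2c(Oc3cc(OC)cc(OCOC)c3C(=O)OC)c(OCc3ccccc3)cc(OCc3ccccc3)c2C(=O)OCc2ccccc2)OCCO1 | intermediate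
24 | benzyl 2,4-bis(benzyloxy)-5-[3-hydroxy-5-methoxy-2-(methoxycarbonyl)phenoxy]-6-(2-oxoheptyl)benzoate | CCCCCC(=O)Cc1c(Oc2cc(OC)cc(O)c2C(=O)OC)c(OCc2ccccc2)cc(OCc2ccccc2)c1C(=O)OCc1ccccc1 | intermediate
25 | benzyl 2,4-bis(benzyloxy)-5-{5-methoxy-2-(methoxycarbonyl)-3-[(trifluoromethanesulfonyl)oxy]phenoxy}-6-(2-oxoheptyl)benzoate | CCCCCC(=O)Cc1c(Oc2cc(OC)cc(OS(=O)(=O)C(F)(F)F)c2C(=O)OC)c(OCc2ccccc2)cc(OCc2ccccc2)c1C(=O)OCc1ccccc1 | intermediate
26 | hept-1-yne | C#CCCCCC | starting material
27 | benzyl 2,4-bis(benzyloxy)-5-[3-(hept-1-yn-1-yl)-5-methoxy-2-(methoxycarbonyl)phenoxy]-6-(2-oxoheptyl)benzoate | CCCCCC(=O)Cc1c(Oc2cc(OC)cc(C#CCCCCC)c2C(=O)OC)c(OCc2ccccc2)cc(OCc2ccccc2)c1C(=O)OCc1ccccc1 | intermediate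
28 | benzyl 2,4-bis(benzyloxy)-5-[(6-methoxy-1-oxo-3-pentyl-1H-isochromen-8-yl)oxy]-6-(2-oxoheptyl)benzoate | CCCCCC(=O)Cc1c(Oc2cc(OC)cc3cc(CCCCC)oc(=O)c23)c(OCc2ccccc2)cc(OCc2ccccc2)c1C(=O)OCc1ccccc1 | intermediate
29 | β-collatolic acid | CCCCCC(=O)Cc1c(Oc2cc(OC)cc3cc(CCCCC)oc(=O)c23)c(O)cc(O)c1C(=O)O | target

## Step count and least certain steps

Total: 17 steps. Longest linear sequence: 12 steps (steps 5, 6, 8, 9, 10, 11, 12, 13, 14, 15, 16 and 17, from 9).

**Step 11 (key step, proposed new method).** Three processes may compete with the intended sequence: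
- reversible O-carboxylation of phenoxide 20 to an aryl carbonate, whose oxygen may add to the aryne and lead, by acyl shift, to a salicylate ester;
- protonation of the aryl anion before CO2 capture;
- arylation of the product carboxylate by a second aryne.

Fallback by known chemistry, setting out from 18 and returning at 22: purchased 2-fluoro-4,6-dimethoxybenzaldehyde F1 is demethylated at the oxygen ortho to the formyl group (BCl3, CH2Cl2, −78 → 0 °C, chelation control) to 2-fluoro-6-hydroxy-4-methoxybenzaldehyde F2. This is protected (MOMCl, i-Pr2NEt) as 2-fluoro-4-methoxy-6-(methoxymethoxy)benzaldehyde F3. Nucleophilic aromatic substitution of the fluoride, activated by the ortho formyl group, with the phenoxide of 18 (K2CO3, DMF, 100 °C) should give benzyl 2,4-bis(benzyloxy)-5-[2-formyl-5-methoxy-3-(methoxymethoxy)phenoxy]-6-[(2-pentyl-1,3-dioxolan-2-yl)methyl]benzoate F4. Pinnick oxidation (NaClO2, NaH2PO4, 2-methylbut-2-ene, t-BuOH/H2O) then gives 22.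

**Step 3.** Site selectivity may be poor: electrophilic attack at C5, activated by both ether oxygens, may compete with the phenol-directed attack at C6. Fallback by directed metalation, setting out from 4 and returning at 8: 4 is carbamoylated (Et2NCOCl, NaH, THF) to 4-methoxy-2-(methoxymethoxy)phenyl N,N-diethylcarbamate F5. Carbamate-directed ortho-lithiation (s-BuLi, TMEDA, THF, −78 °C) with a chlorotrimethylsilane quench gives 4-methoxy-2-(methoxymethoxy)-6-(trimethylsilyl)phenyl N,N-diethylcarbamate F6. Reductive removal of the carbamate (LiAlH4, THF) gives 4-methoxy-2-(methoxymethoxy)-6-(trimethylsilyl)phenol F7, and sulfonylation (n-BuLi, then Tf2O, −78 °C) gives 8.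

**Step 10.** The aryllithium may attack an ester, or the anion may move to a benzylic ether position, before borylation. Fallback by palladium catalysis, setting out from 16 and returning at 18: Miyaura borylation (B2pin2, Pd(OAc)2, SPhos, KOAc, dioxane, 90 °C) gives benzyl 2,4-bis(benzyloxy)-6-[(2-pentyl-1,3-dioxolan-2-yl)methyl]-5-(4,4,5,5-tetramethyl-1,3,2-dioxaborolan-2-yl)benzoate F8, which is oxidised (H2O2, aq. NaOH, 0 °C) to 18.

**Step 16.** The ring may close 5-exo to an alkylidene phthalide, the alkyne may be hydrated, or the ketone may bind gold and slow the catalysis. Fallback by electrophilic cyclisation, setting out from 27 and returning at 28: iodolactonisation (I2, NaHCO3, MeCN, rt), which for 2-alkynylbenzoate esters should be 6-endo, gives benzyl 2,4-bis(benzyloxy)-5-[(4-iodo-6-methoxy-1-oxo-3-pentyl-1H-isochromen-8-yl)oxy]-6-(2-oxoheptyl)benzoate F9. Reductive deiodination with zerovalent palladium (Pd(PPh3)4, HCO2Na, DMF, 60 °C) gives 28.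

**Step 17.** The Lewis acid may promote cyclodehydration of the ring A keto acid to a second isocoumarin, or the hindered benzyl ester may cleave incompletely. Fallback by hydrogenolysis, setting out from 28 and arriving directly at 29: H2 (1 atm), Pd(OH)2/C, EtOAc, rt, stopped as soon as the three benzyl groups are gone so that the C3=C4 bond of the lactone is not reduced. This fallback makes no new compound (entry F0).

## Further compounds

F1 | step 11 | 2-fluoro-4,6-dimethoxybenzaldehyde (purchased) | COc1cc(OC)c(C=O)c(F)c1
F2 | step 11 | 2-fluoro-6-hydroxy-4-methoxybenzaldehyde | COc1cc(O)c(C=O)c(F)c1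
F3 | step 11 | 2-fluoro-4-methoxy-6-(methoxymethoxy)benzaldehyde | COCOc1cc(OC)cc(F)c1C=O
F4 | step 11 | benzyl 2,4-bis(benzyloxy)-5-[2-formyl-5-methoxy-3-(methoxymethoxy)phenoxy]-6-[(2-pentyl-1,3-dioxolan-2-yl)methyl]benzoate | CCCCCC1(Cc2c(Oc3cc(OC)cc(OCOC)c3C=O)c(OCc3ccccc3)cc(OCc3ccccc3)c2C(=O)OCc2ccccc2)OCCO1
F5 | step 3 | 4-methoxy-2-(methoxymethoxy)phenyl N,N-diethylcarbamate | COCOc1cc(OC)ccc1OC(=O)N(CC)CC
F6 | step 3 | 4-methoxy-2-(methoxymethoxy)-6-(trimethylsilyl)phenyl N,N-diethylcarbamate | COCOc1cc(OC)cc([Si](C)(C)C)c1OC(=O)N(CC)CC
F7 | step 3 | 4-methoxy-2-(methoxymethoxy)-6-(trimethylsilyl)phenol | COCOc1cc(OC)cc([Si](C)(C)C)c1O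
F8 | step 10 | benzyl 2,4-bis(benzyloxy)-6-[(2-pentyl-1,3-dioxolan-2-yl)methyl]-5-(4,4,5,5-tetramethyl-1,3,2-dioxaborolan-2-yl)benzoate | CCCCCC1(Cc2c(B3OC(C)(C)C(C)(C)O3)c(OCc3ccccc3)cc(OCc3ccccc3)c2C(=O)OCc2ccccc2)OCCO1
F9 | step 16 | benzyl 2,4-bis(benzyloxy)-5-[(4-iodo-6-methoxy-1-oxo-3-pentyl-1H-isochromen-8-yl)oxy]-6-(2-oxoheptyl)benzoate | CCCCCC(=O)Cc1c(Oc2cc(OC)cc3c(I)c(CCCCC)oc(=O)c23)c(OCc2ccccc2)cc(OCc2ccccc2)c1C(=O)OCc1ccccc1
F0 | step 17 | none | none
A1 | alternative 1 | allyl 2,4-dihydroxy-5-[(6-methoxy-1-oxo-3-pentyl-1H-isochromen-8-yl)oxy]-6-[(2-pentyl-1,3-dioxolan-2-yl)methyl]benzoate | C=CCOC(=O)c1c(O)cc(O)c(Oc2cc(OC)cc3cc(CCCCC)oc(=O)c23)c1CC1(CCCCC)OCCO1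
A2 | alternative 1 | allyl 6-[(6-methoxy-1-oxo-3-pentyl-1H-isochromen-8-yl)oxy]-3,5,7-trioxo-8-(2-pentyl-1,3-dioxolan-2-yl)octanoate | C=CCOC(=O)CC(=O)CC(=O)C(Oc1cc(OC)cc2cc(CCCCC)oc(=O)c12)C(=O)CC1(CCCCC)OCCO1
A3 | alternative 1 | 8-hydroxy-6-methoxy-3-pentyl-1H-isochromen-1-one | CCCCCc1cc2cc(OC)cc(O)c2c(=O)o1
A4 | alternative 2 | methyl 2-{3-(tert-butoxycarbonyl)-4,6-bis(methoxymethoxy)-2-[(2-pentyl-1,3-dioxolan-2-yl)methyl]phenoxy}-4-hydroxy-6-[(2-pentyl-1,3-dioxolan-2-yl)methyl]benzoate | CCCCCC1(Cc2cc(O)cc(Oc3c(CC4(CCCCC)OCCO4)c(C(=O)OC(C)(C)C)c(OCOC)cc3OCOC)c2C(=O)OC)OCCO1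
A5 | alternative 2 | tert-butyl 3-(ethynyloxy)-4,6-bis(methoxymethoxy)-2-[(2-pentyl-1,3-dioxolan-2-yl)methyl]benzoate | C#COc1c(CC2(CCCCC)OCCO2)c(C(=O)OC(C)(C)C)c(OCOC)cc1OCOC
A6 | alternative 2 | methyl 2-diazo-4-methylidene-3-oxo-5-(2-pentyl-1,3-dioxolan-2-yl)pentanoate | C=C(CC1(CCCCC)OCCO1)C(=O)C(=[N+]=[N-])C(=O)OC
A7 | alternative 3 | benzyl 2,4-bis(benzyloxy)-5-[(6-methoxy-1-oxo-3-pentyl-1H-isochromen-8-yl)oxy]-6-[(2-pentyl-1,3-dioxolan-2-yl)methyl]benzoate | CCCCCC1(Cc2c(Oc3cc(OC)cc4cc(CCCCC)oc(=O)c34)c(OCc3ccccc3)cc(OCc3ccccc3)c2C(=O)OCc2ccccc2)OCCO1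
A8 | alternative 3 | 2-{4,6-bis(benzyloxy)-3-[(benzyloxy)carbonyl]-2-[(2-pentyl-1,3-dioxolan-2-yl)methyl]phenoxy}-4-methoxybenzoic acid | CCCCCC1(Cc2c(Oc3cc(OC)ccc3C(=O)O)c(OCc3ccccc3)cc(OCc3ccccc3)c2C(=O)OCc2ccccc2)OCCO1
A9 | alternative 3 | 1-[dimethyl(oxo)-λ6-sulfanylidene]heptan-2-one | CCCCCC(=O)C=S(C)(C)=O
A10 | alternative 3 | 2-bromo-4-methoxybenzoic acid | COc1ccc(C(=O)O)c(Br)c1
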